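**Retrosynthetic overview**
- The only key disconnection is the diaryl ether C–O bond of target 7 on the ring-B side: the mono-phenoxide 6 of tetrabromocatechol 5 plus the aryl-cation equivalent 4, metal-free so no C–Br bond is touched.
- Ring B comes from 1,3-dibromobenzene 1: two molecules of 1 are joined through iodine(III) (via 2 and 3) to the symmetric bis(2,4-dibromophenyl)iodonium chloride 4, both C–I bonds forming by electrophilic substitution at C-4 of 1.
- Ring A is commercial tetrabromocatechol 5, bought with all four bromines in place.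
- No ring is formed; both benzene rings are bought. Order: make 4, then join it to 5 in the last step.

Assumption: the target has no stereocentre or other stereo-element (it is achiral), so "single enantiomer" needs no stereocontrol.

**Step 1**
Reactants: 1 1,3-dibromobenzene (2 equiv per iodine(III); the first molecule is iodinated to 2, the second arylates 2 and is entered again under the reagents)
Product: 4 bis(2,4-dibromophenyl)iodonium chloride, via 2,4-dibromo-1-iodosylbenzene 2 (not isolated), via bis(2,4-dibromophenyl)iodonium hydrogen sulfate 3 (not isolated)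
Conditions: I2/KIO3 (1:3 mol), conc. H2SO4, rt, 16 h; then 1 (2 equiv per I(III)), 0 °C → rt, 24–48 h; ice/H2O; aq. HCl; filter, wash (H2O, Et2O), recrystallise
Reagents that add atoms: 1,3-dibromobenzene (second equivalent of 1), Brc1cccc(Br)c1; iodine, II; potassium iodate, [K+].[O-]I(=O)=O; hydrochloric acid, Cl
Why: Beringer-type iodyl sulfate synthesis of a diaryliodonium salt, in which I(III) from comproportionation of I2/KIO3 attacks two molecules of 1 in turn by electrophilic aromatic substitution at C-4 (para to one Br, ortho to the other; C-2 is sterically blocked and C-5 is meta to both), and chloride metathesis precipitates the salt.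

**Step 2**
Reactants: 4 bis(2,4-dibromophenyl)iodonium chloride, 5 3,4,5,6-tetrabromobenzene-1,2-diol (tetrabromocatechol)
Product: 7 3,4,5,6-tetrabromo-2-(2,4-dibromophenoxy)phenol, via monosodium 3,4,5,6-tetrabromocatecholate 6 (not isolated)
Conditions: 5 (3 equiv), NaOH (1.5 equiv), H2O/1,4-dioxane 1:1, N2, rt; then 4 (1 equiv), reflux, 2 h; aq. HCl work-up; chromatography (excess 5 recovered)
Reagents that add atoms: none
Why: Metal-free O-arylation of a phenoxide by a diaryliodonium salt (ligand exchange then ligand coupling at iodine(III)), where the symmetric salt can transfer only 2,4-dibromophenyl, no C–Br bond reacts, and excess 5 with substoichiometric base holds the reaction at mono-arylation.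

**Compound list**
1 | 1,3-dibromobenzene | Brc1cccc(Br)c1 | starting material
2 | 2,4-dibromo-1-iodosylbenzene (present in H2SO4 in its protonated/sulfated form) | O=Ic1ccc(Br)cc1Br | intermediate
3 | bis(2,4-dibromophenyl)iodonium hydrogen sulfate | OS(=O)(=O)[O-].Brc1ccc([I+]c2ccc(Br)cc2Br)c(Br)c1 | intermediate
4 | bis(2,4-dibromophenyl)iodonium chloride | [Cl-].Brc1ccc([I+]c2ccc(Br)cc2Br)c(Br)c1 | intermediate
5 | 3,4,5,6-tetrabromobenzene-1,2-diol (tetrabromocatechol) | Oc1c(O)c(Br)c(Br)c(Br)c1Br | starting material
6 | monosodium 3,4,5,6-tetrabromocatecholate | [Na+].[O-]c1c(O)c(Br)c(Br)c(Br)c1Br | intermediate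
7 | 3,4,5,6-tetrabromo-2-(2,4-dibromophenoxy)phenol (achiral) | Oc1c(Br)c(Br)c(Br)c(Br)c1Oc1ccc(Br)cc1Br | target

**Totals**
Total step count: 2. Longest linear sequence: 2 (1 → 4 → 7).

**Steps most likely to fail**
The route has only two steps, so both are ranked; there is no third step.

1. Step 2 (highest risk). The hydrogen-bonded, electron-poor and doubly ortho-substituted phenoxide 6 may react slowly, and product 7 can be arylated a second time. Fallback, setting out from 4 and coming back at 7: commercial guaiacol (2-methoxyphenol) is exhaustively brominated (excess Br2, cat. Fe, CHCl3/AcOH, reflux) to 3,4,5,6-tetrabromo-2-methoxyphenol F1, which has only one phenolic oxygen. Its sodium phenoxide (NaOH, H2O/dioxane, reflux) is arylated by 4 to 1,2,3,4-tetrabromo-5-(2,4-dibromophenoxy)-6-methoxybenzene F2. BBr3 (CH2Cl2, 0 °C → rt) then cleaves the methyl ether to give 7.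

2. Step 1. Compound 1 is a deactivated arene, so conversion may be low or the salt may contain isomers. Fallback, setting out from 1 and coming back at 7: iodination of 1 (NIS, TfOH, CH2Cl2, 0 °C → rt) gives 2,4-dibromo-1-iodobenzene F3. One-pot oxidation and arylation (mCPBA, TsOH·H2O, MeCN, 55 °C; then commercial 1,3,5-trimethoxybenzene, rt) gives (2,4-dibromophenyl)(2,4,6-trimethoxyphenyl)iodonium p-toluenesulfonate F4. F4 arylates 5 (3 equiv, K2CO3 1.5 equiv, MeCN, 60 °C), the trimethoxyphenyl group acting as a non-transferred dummy ligand, to give 7 directly.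

**Further compounds**
F1 | step 2 | 3,4,5,6-tetrabromo-2-methoxyphenol | COc1c(O)c(Br)c(Br)c(Br)c1Br
F2 | step 2 | 1,2,3,4-tetrabromo-5-(2,4-dibromophenoxy)-6-methoxybenzene | COc1c(Br)c(Br)c(Br)c(Br)c1Oc1ccc(Br)cc1Br
F3 | step 1 | 2,4-dibromo-1-iodobenzene | Ic1ccc(Br)cc1Br
F4 | step 1 | (2,4-dibromophenyl)(2,4,6-trimethoxyphenyl)iodonium p-toluenesulfonate | Cc1ccc(S(=O)(=O)[O-])cc1.COc1cc(OC)c([I+]c2ccc(Br)cc2Br)c(OC)c1
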